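Follow the gas.

| setting | summer | noon | flask |
|---|---|---|---|
| left-handed substrate | 0.074 M | 0.15 M | 0.074 M |
| right-handed substrate | 0.074 M | 0.15 M | 0.074 M |
| gas | 3.8 mM (held) | 3.8 mM (held) | 3.8 mM (held) |
| catalyst | 0.24 mol% | 0.24 mol% | 0.24 mol% |
| remark | the very flask that is asked about, followed so far | run made earlier |  |

- summer (time / min: left-handed product / %, left-handed substrate / %): 1.33: 0.1, 49.8; 4.00: 2.0, 47.7; 8.00: 4.1, 45.6; 10.0: 5.0, 44.2; 15.0: 8.5, 41.7
- noon (time / min: left-handed product / %, left-handed substrate / %): 1.50: 0.3, 49.6; 3.00: 1.1, 49.1; 6.00: 1.2, 47.6; 10.0: 3.3, 46.6; 20.0: 7.1, 43.3

(standard deviation of a reading: 0.5 percentage points)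

- catalyst is single-handed; left-handed substrate and right-handed substrate are mirror images of each other, charged as a racemate, each of them at the stated concentration
- at the start none of the gas is in solution

- apparent order in catalyst when 5.0 % of the left-handed substrate and right-handed substrate together are converted (percent change of the rate of making left-handed product for one percent more catalyst charged)
- factor on the rate of making left-handed product when 5.0 % of the left-handed substrate and right-handed substrate together are converted if catalyst is charged twice over

Compare two rates: the rate of making left-handed product in the summer flask, and the ceiling, the rate at which gas enters liquid holding none. Read the left-handed product between 4.00 min and 15.0 min: the summer run makes 0.00591 /min of its charge. The noon run, read between 3.00 min and 20.0 min, makes 0.00353 /min of its own charge. That charge is 2.03 times the summer one, so this equals 0.00715 /min of the summer charge.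

Noon has the same loading, so substrate and catalyst both grow by that factor, and I take the reaction's speed to grow by its square. Treat the two as resistances in series: the inverse rate is the inverse ceiling plus the inverse reaction speed. The two runs then give a ceiling of 0.00767 /min. Call the rate over the ceiling the gas share, 0.770 for the summer flask, which runs below its ceiling; at this reading, neither gas entry nor the reaction is by itself the rate-limiting step. The order in catalyst is one minus the share, 0.230, and doubled catalyst gives two over one plus the share, 1.13; the scatter makes both rough.

The forecast gives 0.35 and 1.22, reading “gas supply partly limiting the rate”, and my order is lower.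

The summer flask gives an order of 0.20 and a factor of 1.11.

    gas ⇌ partner, rate k1*(csat - [partner]) (kL = 0.00480 /s)
    partner + catalyst + right-handed substrate → catalyst + right-handed product (k = 100 /M²/s)
    catalyst ⇌ dormant form (K = 0.500, k = 4.20 × 10⁻⁴ /s)
    partner + catalyst + left-handed substrate → catalyst + left-handed product (k = 2000 /M²/s)

Partner, the dissolved gas, stood in the summer flask at 6.35 × 10⁻⁴ M after 5.00 min, which is 16.7 % of saturation. Now carry the share to the noon run: scaled by that run's rate, it becomes 0.932, which puts the noon run's order in catalyst at about 0.0684.

The readings stem from a simulated flask for substances that don't exist; the scatter is artificial.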